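## Structural features

The target 27 is a 3,4-dihydro-2H-chromen-2-one whose ring A is not aromatic. C8 is a quaternary sp3 carbon with two 3-methylbut-2-enyl groups, C7 is a ketone, C5 an enol, C6 carries the (2R)-2-methylbutanoyl group, and the C4a=C8a enol double bond carries O1, which closes the lactone through C2 and C3 to the phenyl-bearing C4. Ring A is therefore a fully substituted 3,5-dioxygenated 6,6-dialkylcyclohexa-2,4-dienone that cannot tautomerise to a phloroglucinol. The two stereocentres, C4 (S) and C2' of the acyl chain (R), are six bonds apart and cannot control one another. C4 is benzylic but not enolisable, whereas C2' is alpha to a ketone and is the configurationally delicate one. The fragile groups are the two trisubstituted alkenes (they cyclise onto neighbouring enol oxygens under acid), the enol lactone (an acyl donor towards hydroxide and nucleophiles), the C4–C4a bond (formally a Michael bond, so strong base is to be avoided) and the gem-diallyl dienone (sigmatropic shifts on long heating). The real difficulty is ring A: the quaternary C8 between two oxygenated carbons, and the need to tell O5 from O8a, both of which are ortho to C4a and could each close a six-membered lactone. The key step uses the fact that C7, C4a, C8a and C8 map onto a 4,4-dialkyl-3-alkoxycyclobutenone and C5–C6 onto an alkoxyalkyne. C8 is then quaternary before ring A exists, and O8a and O5 arrive on different fragments and can carry different groups.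

## Logic of the disconnections

27 to 24 and 25: the C6–C1' bond is cut. A 2-acyl-1,3-dione is the thermodynamic product of O-to-C acyl transfer, so the acyl group and its epimerisable centre can come last. This removes one stereocentre and the triketone. The forward step must transfer the acyl group without enolising C2' and without disturbing the lactone.

24 to 23: the O5–H is traced back to an O5–ethyl vinylogous ester. O5 stays masked until the lactone exists, so only one oxygen can lactonise. The forward step must cleave one vinylogous ester under conditions that spare the alkenes and the lactone.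

23 to 22: the lactone O1–C2 bond is cut. With O5 ethylated, O8a is the only ring oxygen that can close, so the regiochemistry is fixed by construction. The forward step is a mild dehydrative closure.

22 to 20: the O8a–CH2 bond of a 2-(trimethylsilyl)ethyl ether and the O–CH3 bond of the ester are cut. The silylethyl group is removable by fluoride while O5–ethyl stays; a version with two ethyl groups would leave O5 and O8a indistinguishable and would need aqueous acid twice. The forward step must free O8a and the acid without touching O5.

20 to 15 and 16 (key step): C6–C7 and C4a–C5 are cut; C7–C8 is broken and re-formed inside the cascade. Ring A collapses to a four-membered ring plus a two-carbon alkyne, and the oxygen pattern follows from the two partners. The forward step needs the ketene–alkyne addition to occur in one orientation and the strained ring to open at a tolerable temperature.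

15 to 12 and 9: C7–C8 and C4a–C8a of the four-membered ring are cut (ketene plus ketene acetal), followed by loss of silanol. This separates a chiral C3–C4–C4a–C7 half from an achiral C8–C8a half. The chiral fragment is made the ketene, so it never meets a strong base. The forward step needs ring closure of the zwitterion to outrun silyl transfer.

12 to 11 to 10: the C–Cl bond and then the ester C–O bond are cut, the latter made by desymmetrising methanolysis. C4 is defined only by which carbonyl carries the methyl ester, so the forward steps need high enantioselection and no exchange of the two arms.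

9 to 7 to 6 to 4 to 1 and 2: the O–Si bond, the ester C–O bond, one C–CO2H bond (decarboxylation) and the two C–C bonds to the prenyl groups are cut in turn. This is standard malonate chemistry with no selectivity issue.

## Other disconnections considered

Alternative 1: The aryl C8a–O1 bond of an aromatic lactone is cut. In the forward step the trivalent iodine reagent PhI(OCOCF3)2, activated by BF3·OEt2, oxidises the dimethoxyphenyl ring of (3S)-3-(3,5-dimethoxyphenyl)-3-phenylpropanoic acid A1, and the carboxyl group closes onto the ortho carbon to give (4S)-5,7-dimethoxy-4-phenylchroman-2-one A2 with C4 untouched.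
- In favour: A1 is within reach of asymmetric conjugate arylation, the two ortho positions are equivalent, and oxidative lactonisation of electron-rich arylpropanoic acids is a known reaction type. On mechanistic precedent this alternative is better than the chosen plan.
- Against: A2 has an aromatic ring A, so the hard part of 27 is still ahead. It needs two O-demethylations, acylation at C6 rather than C8, and two C-prenylations at C8 that must dearomatise the ring in competition with O-alkylation, under base that opens the lactone. The oxidant may also attack the doubly benzylic C4–H.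
- Comparison: on structure the chosen plan builds C8 and differentiates the oxygens during ring construction, whereas this one leaves both to the least selective step. On step economy the two are about equal, perhaps slightly in favour of the alternative. Its aromatic endgame is kept as the reserve for step 8.

Alternative 2: C4a–C8a and C6–C7 are cut. In the forward step methyl (3S,8R)-8-methyl-5,7-dioxo-3-phenyldecanoate A3 is converted into its bis(trimethylsilyl) dienol ether A4, which is C-acylated at its terminal carbon (C4a) and its central carbon (C6) by 2,2-bis(3-methylbut-2-enyl)propanedioyl dichloride A5 under TiCl4 or Me3SiOTf. The product is A6, the open-lactone methyl ester of 27.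
- In favour: it is the most convergent plan. The acyl chain, both prenyl groups and all ring carbons arrive in one step, and A6 needs only lactonisation. In A6, O5 is held in the hydrogen bond to the acyl carbonyl, so O8a should react without protecting groups. On step economy it is better than the chosen plan; on lactone regiocontrol it is its equal.
- Against: both carbonyls of A5 are neopentyl-like. Malonyl-type dielectrophiles tend to acylate such dienol ethers once on carbon and once on oxygen, giving a hydroxypyranone. A strong Lewis acid meets two prenyl groups. The C8 centre of A3, alpha to a ketone, is exposed to enolisation during silylation.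
- Comparison: on mechanism both key steps lack direct precedent, but the pericyclic cascade has only one ring size open to it, while the ionic double acylation has a competing O-acylation channel.

Alternative 3: C4a–C5 and C7–C8 are cut. In the forward step the trimethylsilyl enol ether A8 of methyl (3S)-9-methyl-6-(3-methylbut-2-enyl)-5-oxo-3-phenyldec-8-enoate A7 is acylated at both alpha carbons by malonyl dichloride A9 (an Effenberger-type annulation) to give A10.
- In favour: A9 is the cheapest three-carbon unit, A7 is one C–C bond away from 12, and this annulation is a known reaction type for enol ethers. A10 is the ring-opened methyl ester of 24, so the route would rejoin the chosen one before step 12. On step count and on precedent of the reaction type it is equal or better.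
- Against: the second acylation must create the quaternary C8 between two prenyl groups on an acyclic, unorganised substrate. O-acylation to a pyranone is the expected competitor, and HCl is released onto the prenyl groups. A10 has O5 and O8a both free, so lactone regiochemistry is left open.
- Comparison: on structure the chosen plan has the quaternary carbon in place before ring A forms and the oxygens differentiated; this alternative has neither.

Key step: step 8

Remark: 27 is a vinylogous acid and is treated throughout as the 5-hydroxy-7-oxo tautomer drawn in the target structure; the other enol forms of 21, 22, 24 and 27 are the same compounds.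

## Route

Step 1
Reactants: 1 diethyl malonate; 2 prenyl bromide (1-bromo-3-methylbut-2-ene)
Product: 4 diethyl 2,2-bis(3-methylbut-2-en-1-yl)propanedioate, via diethyl 2-prenylmalonate 3 (not isolated)
Conditions: NaH (2.3 equiv), 2 (2.3 equiv), THF/DMF, 0 °C to rt
Reagents that add atoms: none
Why: Double C-alkylation of the malonate anion (malonic ester synthesis); SN2 at the primary allylic carbon keeps the prenyl regiochemistry and the second alkylation is still fast with this unhindered electrophile.

Step 2
Reactants: 4 diethyl 2,2-bis(3-methylbut-2-en-1-yl)propanedioate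
Product: 6 5-methyl-2-(3-methylbut-2-en-1-yl)hex-4-enoic acid, via diprenylmalonic acid 5 (not isolated)
Conditions: KOH, EtOH/H2O, reflux; 1 M HCl, 0 °C, to pH 2; then pyridine, 110 °C
Reagents that add atoms: potassium hydroxide, [K+].[OH-]
Why: Saponification followed by thermal decarboxylation of the disubstituted malonic acid through the usual cyclic transition state; pyridine keeps the medium non-acidic so the alkenes do not lactonise onto the acid.

Step 3
Reactants: 6 5-methyl-2-(3-methylbut-2-en-1-yl)hex-4-enoic acid
Product: 7 2-(trimethylsilyl)ethyl 5-methyl-2-(3-methylbut-2-en-1-yl)hex-4-enoate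
Conditions: Me3SiCH2CH2OH (1.2 equiv), EDC·HCl, DMAP (cat.), CH2Cl2, 0 °C to rt
Reagents that add atoms: 2-(trimethylsilyl)ethanol, C[Si](C)(C)CCO
Why: Steglich esterification; the silylethyl group is chosen because it becomes the O8a substituent of ring A and can later be removed by fluoride while an O-ethyl group stays.

Step 4
Reactants: 7 2-(trimethylsilyl)ethyl 5-methyl-2-(3-methylbut-2-en-1-yl)hex-4-enoate
Product: 9 trimethyl({5-methyl-2-(3-methylbut-2-en-1-yl)-1-[2-(trimethylsilyl)ethoxy]hexa-1,4-dien-1-yl}oxy)silane, via lithium enolate 8 (not isolated)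
Conditions: LiN(iPr)2 (1.1 equiv), THF, −78 °C; then Me3SiCl, −78 °C to rt; pentane, filtration, evaporation, used crude
Reagents that add atoms: chlorotrimethylsilane, C[Si](C)(C)Cl
Why: Deprotonation of the alpha-branched ester and O-silylation of the hindered enolate (silyl ketene acetal formation); the two substituents on the nucleophilic carbon are identical, so there is no double-bond isomer issue.

Step 5
Reactants: 10 3-phenylglutaric anhydride
Product: 11 (3S)-5-methoxy-5-oxo-3-phenylpentanoic acid
Conditions: MeOH (10 equiv), cinchona-alkaloid sulfonamide catalyst (10 mol %, pseudoenantiomer chosen for the S acid), MTBE, rt; acid–base extraction, recrystallisation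
Reagents that add atoms: methanol, CO
Why: Catalytic enantioselective alcoholysis of a prochiral cyclic anhydride, in which the bifunctional catalyst activates methanol by general base catalysis and one enantiotopic carbonyl by hydrogen bonding. This sets C4 of the target: the free acid arm becomes C4a and C7, the ester arm becomes C3 and C2.

Step 6
Reactants: 11 (3S)-5-methoxy-5-oxo-3-phenylpentanoic acid
Product: 12 methyl (3R)-5-chloro-5-oxo-3-phenylpentanoate
Conditions: (COCl)2 (1.2 equiv), DMF (cat.), CH2Cl2, 0 °C, 1 h; evaporated cold and used at once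
Reagents that add atoms: oxalyl chloride, O=C(Cl)C(=O)Cl
Why: Chlorination through the Vilsmeier-type chloroiminium species under cold, neutral conditions; the descriptor changes to R by priority only. The product is not stored because a half-ester acid chloride can exchange its two arms through a cyclic acyloxonium ion, which would racemise a centre defined only by that difference.

Step 7
Reactants: 12 methyl (3R)-5-chloro-5-oxo-3-phenylpentanoate; 9 trimethyl({5-methyl-2-(3-methylbut-2-en-1-yl)-1-[2-(trimethylsilyl)ethoxy]hexa-1,4-dien-1-yl}oxy)silane
Product: 15 methyl (3S)-3-{3,3-bis(3-methylbut-2-en-1-yl)-4-oxo-2-[2-(trimethylsilyl)ethoxy]cyclobut-1-en-1-yl}-3-phenylpropanoate, via ketene 13 (not isolated), via cyclobutanone adduct 14 (not isolated)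
Conditions: 9 (1.5 equiv), Et3N (1.3 equiv), toluene, 0 °C to rt, slow addition of 12; then silica gel
Reagents that add atoms: none
Why: Dehydrochlorination gives ketene 13, whose carbonyl carbon is attacked by the nucleophilic carbon of 9; closure of the zwitterion at the less hindered enolate carbon gives 14 ([2+2] cycloaddition of a ketene with a ketene acetal). Beta-elimination of trimethylsilanol from this beta-siloxy ketone then gives the vinylogous ester 15; the regiochemistry is fixed by polarity and C4 is a spectator.

Step 8
Reactants: 15 methyl (3S)-3-{3,3-bis(3-methylbut-2-en-1-yl)-4-oxo-2-[2-(trimethylsilyl)ethoxy]cyclobut-1-en-1-yl}-3-phenylpropanoate; 16 ethoxyethyne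
Product: 20 methyl (3S)-3-{6-ethoxy-3,3-bis(3-methylbut-2-en-1-yl)-4-oxo-2-[2-(trimethylsilyl)ethoxy]cyclohexa-1,5-dien-1-yl}-3-phenylpropanoate, via vinylketene 17 (not isolated), via 4-vinylcyclobutenone 18 (not isolated), via dienylketene 19 (not isolated)
Conditions: 16 (5 equiv, solution in hexanes, added in portions), toluene, 110–120 °C, sealed tube, dry, dark
Reagents that add atoms: none
Why: Proposed new method: thermal conrotatory 4-pi opening of 15 breaks C7–C8 and gives vinylketene 17, whose C=C=O unit adds 16 in a [2+2] cycloaddition with the unsubstituted alkyne carbon bonding to the ketene carbonyl carbon C7 and the ethoxy-bearing carbon to C4a, the orientation dictated by the polarisation of an alkoxyalkyne. The resulting 4-vinylcyclobutenone 18 opens again to dienylketene 19, and thermal disrotatory 6-pi electrocyclisation joins C7 to C8 and closes ring A, the only ring formed. The closest known reaction type is the Danheiser benzannulation of cyclobutenones with alkoxy- or siloxyalkynes, which runs through the same three pericyclic events but ends in a phenol by tautomerisation; here C8 carries no hydrogen, so the sequence has to stop at the 6,6-dialkylcyclohexa-2,4-dienone, the same closure by which dienylketenes from ring-opened dienones of this type revert on warming. No stereocentre is created: C8 bears two identical groups, the quaternary carbon of 18 is lost again on ring opening, and C4 is never next to an acidifying group, so its configuration is carried through. The selectivities needed are the orientation of the ketene–alkyne addition, secured by alkyne polarity, and capture of 17 by 16 in preference to reclosure to 15 or reaction with its own prenyl groups, secured by an excess of the electron-rich alkyne added in portions because it slowly loses ethene at this temperature. The driving force is the release of the strain of two four-membered rings and the formation of a doubly vinylogous ester.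

Step 9
Reactants: 20 methyl (3S)-3-{6-ethoxy-3,3-bis(3-methylbut-2-en-1-yl)-4-oxo-2-[2-(trimethylsilyl)ethoxy]cyclohexa-1,5-dien-1-yl}-3-phenylpropanoate
Product: 22 (3S)-3-[6-ethoxy-2-hydroxy-3,3-bis(3-methylbut-2-en-1-yl)-4-oxocyclohexa-1,5-dien-1-yl]-3-phenylpropanoic acid, via enol methyl ester 21 (not isolated)
Conditions: Bu4NF (2.5 equiv), THF, 0 °C to rt; then LiOH·H2O (3 equiv), THF/H2O, rt; cold 1 M HCl to pH 3
Reagents that add atoms: lithium hydroxide, [Li+].[OH-]
Why: Fluoride attacks silicon and the silylethyl ether fragments to ethene, Me3SiF and the O8a enolate (beta-elimination as for 2-(trimethylsilyl)ethyl esters, the leaving group being a vinylogous carboxylate); hydroxide then saponifies the methyl ester. The O5 ethyl vinylogous ester should survive because ring A is an anion once O8a is free and no longer accepts hydroxide at C5.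

Step 10
Reactants: 22 (3S)-3-[6-ethoxy-2-hydroxy-3,3-bis(3-methylbut-2-en-1-yl)-4-oxocyclohexa-1,5-dien-1-yl]-3-phenylpropanoic acid
Product: 23 (4S)-5-ethoxy-8,8-bis(3-methylbut-2-en-1-yl)-4-phenyl-3,4-dihydro-2H-chromene-2,7(8H)-dione
Conditions: EDC·HCl (1.3 equiv), DMAP (0.1 equiv), CH2Cl2, 0 °C to rt
Reagents that add atoms: none
Why: Steglich-type lactonisation (carbodiimide activation of the acid, attack by the enol oxygen through a six-membered transition state); O8a is the only ring oxygen that is free and within reach because O5 is still ethylated, so the lactone regiochemistry is fixed by construction.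

Step 11
Reactants: 23 (4S)-5-ethoxy-8,8-bis(3-methylbut-2-en-1-yl)-4-phenyl-3,4-dihydro-2H-chromene-2,7(8H)-dione
Product: 24 (4S)-5-hydroxy-8,8-bis(3-methylbut-2-en-1-yl)-4-phenyl-3,4-dihydro-2H-chromene-2,7(8H)-dione
Conditions: 1 M HCl (aq)/THF 1:4, 0 °C to rt, stopped at full conversion
Reagents that add atoms: water, O
Why: Acid-catalysed hydrolysis of the one remaining vinylogous ester (protonation at C6, addition of water at C5, loss of ethanol); dilute acid at room temperature is used because a push–pull enol ether is protonated much faster than an isolated trisubstituted alkene, and an enol lactone of this kind should not be hydrolysed under such conditions.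

Step 12
Reactants: 24 (4S)-5-hydroxy-8,8-bis(3-methylbut-2-en-1-yl)-4-phenyl-3,4-dihydro-2H-chromene-2,7(8H)-dione; 25 (2R)-2-methylbutanoic acid
Product: 27 (4S)-5-hydroxy-6-[(2R)-2-methylbutanoyl]-8,8-bis(3-methylbut-2-en-1-yl)-4-phenyl-3,4-dihydro-2H-chromene-2,7(8H)-dione, via enol ester 26 (not isolated)
Conditions: 25 (1.1 equiv), DCC (1.2 equiv), DMAP (1.3 equiv), CH2Cl2, 0 °C to rt
Reagents that add atoms: none
Why: Steglich O-acylation of the vinylogous acid gives enol ester 26, and DMAP then mediates the 1,3 O-to-C acyl shift to C6, the only carbon between two enolisable carbonyls, giving the hydrogen-bonded triketone as the thermodynamic product. The acid is activated without an added amine base, so C2' is not expected to enolise and C4 is untouched; should the lactone acyl group move between O8a and O5 under DMAP, the chelated triketone of 27 would remain the favoured isomer.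

## Compound list

1 | diethyl malonate | CCOC(=O)CC(=O)OCC | starting material
2 | prenyl bromide (1-bromo-3-methylbut-2-ene) | CC(C)=CCBr | starting material
3 | diethyl 2-(3-methylbut-2-en-1-yl)propanedioate | CCOC(=O)C(CC=C(C)C)C(=O)OCC | intermediate (not isolated)
4 | diethyl 2,2-bis(3-methylbut-2-en-1-yl)propanedioate | CCOC(=O)C(CC=C(C)C)(CC=C(C)C)C(=O)OCC | intermediate
5 | 2,2-bis(3-methylbut-2-en-1-yl)propanedioic acid | OC(=O)C(CC=C(C)C)(CC=C(C)C)C(=O)O | intermediate (not isolated)
6 | 5-methyl-2-(3-methylbut-2-en-1-yl)hex-4-enoic acid | CC(C)=CCC(CC=C(C)C)C(=O)O | intermediate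
7 | 2-(trimethylsilyl)ethyl 5-methyl-2-(3-methylbut-2-en-1-yl)hex-4-enoate | CC(C)=CCC(CC=C(C)C)C(=O)OCC[Si](C)(C)C | intermediate
8 | lithium enolate of 7 | [Li+].CC(C)=CCC(CC=C(C)C)=C([O-])OCC[Si](C)(C)C | intermediate (not isolated)
9 | trimethyl({5-methyl-2-(3-methylbut-2-en-1-yl)-1-[2-(trimethylsilyl)ethoxy]hexa-1,4-dien-1-yl}oxy)silane | CC(C)=CCC(CC=C(C)C)=C(OCC[Si](C)(C)C)O[Si](C)(C)C | intermediate
10 | 3-phenylglutaric anhydride (4-phenyloxane-2,6-dione) | O=C1CC(c2ccccc2)CC(=O)O1 | starting material
11 | (3S)-5-methoxy-5-oxo-3-phenylpentanoic acid | COC(=O)C[C@H](CC(=O)O)c1ccccc1 | intermediate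
12 | methyl (3R)-5-chloro-5-oxo-3-phenylpentanoate | COC(=O)C[C@H](CC(=O)Cl)c1ccccc1 | intermediate
13 | methyl (3R)-5-oxo-3-phenylpent-4-enoate (ketene) | COC(=O)C[C@H](C=C=O)c1ccccc1 | intermediate (not isolated)
14 | methyl (3R)-3-{3,3-bis(3-methylbut-2-en-1-yl)-4-oxo-2-[2-(trimethylsilyl)ethoxy]-2-(trimethylsilyloxy)cyclobutyl}-3-phenylpropanoate (mixture at the two ring stereocentres) | C[Si](C)(C)CCOC1(O[Si](C)(C)C)C([C@H](c2ccccc2)CC(=O)OC)C(=O)C1(CC=C(C)C)CC=C(C)C | intermediate (not isolated)
15 | methyl (3S)-3-{3,3-bis(3-methylbut-2-en-1-yl)-4-oxo-2-[2-(trimethylsilyl)ethoxy]cyclobut-1-en-1-yl}-3-phenylpropanoate | C[Si](C)(C)CCOC1=C([C@H](c2ccccc2)CC(=O)OC)C(=O)C1(CC=C(C)C)CC=C(C)C | intermediate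
16 | ethoxyethyne | CCOC#C | starting material
17 | methyl (3S)-9-methyl-6-(3-methylbut-2-en-1-yl)-4-(oxomethylidene)-3-phenyl-5-[2-(trimethylsilyl)ethoxy]deca-5,8-dienoate (vinylketene) | O=C=C([C@H](c1ccccc1)CC(=O)OC)C(OCC[Si](C)(C)C)=C(CC=C(C)C)CC=C(C)C | intermediate (not isolated)
18 | methyl (3S)-3-(2-ethoxy-1-{5-methyl-2-(3-methylbut-2-en-1-yl)-1-[2-(trimethylsilyl)ethoxy]hexa-1,4-dien-1-yl}-4-oxocyclobut-2-en-1-yl)-3-phenylpropanoate (either configuration at the ring carbon) | O=C1C=C(OCC)C1([C@H](c1ccccc1)CC(=O)OC)C(OCC[Si](C)(C)C)=C(CC=C(C)C)CC=C(C)C | intermediate (not isolated)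
19 | methyl (3S)-4-(1-ethoxy-3-oxoprop-2-en-1-ylidene)-9-methyl-6-(3-methylbut-2-en-1-yl)-3-phenyl-5-[2-(trimethylsilyl)ethoxy]deca-5,8-dienoate (dienylketene; ketenyl carbon and C8a cis about C5=C4a) | O=C=C/C(OCC)=C(\C(OCC[Si](C)(C)C)=C(CC=C(C)C)CC=C(C)C)[C@H](c1ccccc1)CC(=O)OC | intermediate (not isolated)
20 | methyl (3S)-3-{6-ethoxy-3,3-bis(3-methylbut-2-en-1-yl)-4-oxo-2-[2-(trimethylsilyl)ethoxy]cyclohexa-1,5-dien-1-yl}-3-phenylpropanoate | C[Si](C)(C)CCOC1=C([C@H](c2ccccc2)CC(=O)OC)C(OCC)=CC(=O)C1(CC=C(C)C)CC=C(C)C | intermediate
21 | methyl (3S)-3-[6-ethoxy-2-hydroxy-3,3-bis(3-methylbut-2-en-1-yl)-4-oxocyclohexa-1,5-dien-1-yl]-3-phenylpropanoate (formed as its tetrabutylammonium enolate) | CCOC1=CC(=O)C(CC=C(C)C)(CC=C(C)C)C(O)=C1[C@H](c1ccccc1)CC(=O)OC | intermediate (not isolated)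
22 | (3S)-3-[6-ethoxy-2-hydroxy-3,3-bis(3-methylbut-2-en-1-yl)-4-oxocyclohexa-1,5-dien-1-yl]-3-phenylpropanoic acid | CCOC1=CC(=O)C(CC=C(C)C)(CC=C(C)C)C(O)=C1[C@H](c1ccccc1)CC(=O)O | intermediate
23 | (4S)-5-ethoxy-8,8-bis(3-methylbut-2-en-1-yl)-4-phenyl-3,4-dihydro-2H-chromene-2,7(8H)-dione | CCOC1=CC(=O)C(CC=C(C)C)(CC=C(C)C)C2=C1[C@H](c1ccccc1)CC(=O)O2 | intermediate
24 | (4S)-5-hydroxy-8,8-bis(3-methylbut-2-en-1-yl)-4-phenyl-3,4-dihydro-2H-chromene-2,7(8H)-dione | OC1=CC(=O)C(CC=C(C)C)(CC=C(C)C)C2=C1[C@H](c1ccccc1)CC(=O)O2 | intermediate
25 | (2R)-2-methylbutanoic acid | CC[C@@H](C)C(=O)O | starting material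
26 | (4S)-8,8-bis(3-methylbut-2-en-1-yl)-2,7-dioxo-4-phenyl-3,4,7,8-tetrahydro-2H-chromen-5-yl (2R)-2-methylbutanoate | CC[C@@H](C)C(=O)OC1=CC(=O)C(CC=C(C)C)(CC=C(C)C)C2=C1[C@H](c1ccccc1)CC(=O)O2 | intermediate (not isolated)
27 | (4S)-5-hydroxy-6-[(2R)-2-methylbutanoyl]-8,8-bis(3-methylbut-2-en-1-yl)-4-phenyl-3,4-dihydro-2H-chromene-2,7(8H)-dione | CC[C@@H](C)C(=O)C1=C(O)C2=C(OC(=O)C[C@H]2c2ccccc2)C(CC=C(C)C)(CC=C(C)C)C1=O | target

## Step count and least certain steps

Total: 12 steps. Longest linear sequence: 10 steps (steps 1–4, then 7–12); the chiral branch (steps 5 and 6) joins at step 7.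

Step 8 (key step, beyond known chemistry). The most likely failure is that the alkoxy-stabilised, gem-dialkyl cyclobutenone opens only at a temperature where 16 is consumed by its own loss of ethene, so the vinylketene recloses or is captured by one of its prenyl groups. A second risk is [3,3] shifts of the gem-diprenyl dienone on long heating. The fallback uses known chemistry only and abandons the four-membered ring. It sets out from 2 and 25, together with purchased 5,7-dihydroxycoumarin and phenylboronic acid, and comes back at 27. 5,7-Dihydroxycoumarin is silylated (t-BuMe2SiCl, imidazole) to 5,7-bis(tert-butyldimethylsilyloxy)-2H-chromen-2-one F1. Hayashi–Miyaura 1,4-addition of PhB(OH)2 (Rh(acac)(C2H4)2, SEGPHOS enantiomer chosen for the S product, dioxane/H2O, 60 °C) should give (4S)-5,7-bis(tert-butyldimethylsilyloxy)-4-phenylchroman-2-one F2. Bu4NF/AcOH then frees (4S)-5,7-dihydroxy-4-phenylchroman-2-one F3. Friedel–Crafts acylation with 25 (BF3·OEt2) at C6, the carbon between the two free hydroxyls, gives (4S)-5,7-dihydroxy-6-[(2R)-2-methylbutanoyl]-4-phenylchroman-2-one F4. Two C-prenylations at C8 with 2 (aqueous KOH, 0 °C, then acidification to reclose the lactone) dearomatise ring A and should deliver 27.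

Step 7. The zwitterion formed from the ketene and the silyl ketene acetal can pass its silyl group from one oxygen to the other and end as an open-chain silyl enol ether of a beta-keto ester instead of closing to the four-membered ring. Dimerisation of the ketene and fragmentation of the strained adduct on work-up are further losses. The fallback builds the four-membered ring by the ketene–alkoxyalkyne cycloaddition and attaches the side chain afterwards; it sets out from 6 and 16 and comes back at 15. Acid 6 is converted ((COCl)2, DMF cat.) into 5-methyl-2-(3-methylbut-2-en-1-yl)hex-4-enoyl chloride F5. Et3N in the presence of 16 gives 3-ethoxy-4,4-bis(3-methylbut-2-en-1-yl)cyclobut-2-en-1-one F6. Exchange of the vinylogous ester with 2-(trimethylsilyl)ethanol (pyridinium tosylate cat., benzene, removal of ethanol) gives 4,4-bis(3-methylbut-2-en-1-yl)-3-[2-(trimethylsilyl)ethoxy]cyclobut-2-en-1-one F7. Iodination at C2 (I2, pyridine) gives 2-iodo-4,4-bis(3-methylbut-2-en-1-yl)-3-[2-(trimethylsilyl)ethoxy]cyclobut-2-en-1-one F8. Suzuki–Miyaura coupling with methyl (E)-3-(pinacolboryl)acrylate (Pd(PPh3)4, K3PO4) gives methyl (2E)-3-{3,3-bis(3-methylbut-2-en-1-yl)-4-oxo-2-[2-(trimethylsilyl)ethoxy]cyclobut-1-en-1-yl}prop-2-enoate F9. Asymmetric conjugate addition of PhB(OH)2 ([RhCl(C2H4)2]2 with a chiral diene ligand chosen for the S product, KOH cat., dioxane/H2O) then sets C4 and gives 15.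

Step 11. Acid may protonate a prenyl double bond and let it cyclise onto the neighbouring enol oxygen, or may open the enol lactone, after which reclosure would no longer be regiocontrolled. The fallback sets out from 23 and comes back at 24 and cleaves the other bond of the ether. Iodide attacks the ethyl carbon in an SN2 dealkylation under anhydrous, non-acidic conditions (LiI, 2,6-lutidine, 110 °C, or LiCl in DMSO), the way vinylogous esters of polyprenylated triketones are usually unmasked. Aqueous work-up of the lithium enolate gives 24; this fallback makes no new compound (F0).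

Step 5. Incomplete enantioselection in the opening of the anhydride cannot be corrected later, because C4 is defined only by which arm is esterified and every later intermediate would carry the same shortfall. The fallback desymmetrises the diester with an enzyme; it sets out from 10 and comes back at 11. Acid-catalysed methanolysis (MeOH, H2SO4 cat.) gives dimethyl 3-phenylpentanedioate F10. Hydrolysis of one enantiotopic ester group by pig liver esterase or alpha-chymotrypsin in pH 7 buffer, keeping the enzyme that gives the S acid, returns 11.

## Further compounds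

F1 | step 8 | 5,7-bis(tert-butyldimethylsilyloxy)-2H-chromen-2-one | CC(C)(C)[Si](C)(C)Oc1cc(O[Si](C)(C)C(C)(C)C)c2ccc(=O)oc2c1
F2 | step 8 | (4S)-5,7-bis(tert-butyldimethylsilyloxy)-4-phenylchroman-2-one | CC(C)(C)[Si](C)(C)Oc1cc(O[Si](C)(C)C(C)(C)C)c2c(c1)OC(=O)C[C@H]2c1ccccc1
F3 | step 8 | (4S)-5,7-dihydroxy-4-phenylchroman-2-one | Oc1cc(O)c2c(c1)OC(=O)C[C@H]2c1ccccc1
F4 | step 8 | (4S)-5,7-dihydroxy-6-[(2R)-2-methylbutanoyl]-4-phenylchroman-2-one | CC[C@@H](C)C(=O)c1c(O)cc2OC(=O)C[C@@H](c3ccccc3)c2c1O
F5 | step 7 | 5-methyl-2-(3-methylbut-2-en-1-yl)hex-4-enoyl chloride | CC(C)=CCC(CC=C(C)C)C(Cl)=O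
F6 | step 7 | 3-ethoxy-4,4-bis(3-methylbut-2-en-1-yl)cyclobut-2-en-1-one | CCOC1=CC(=O)C1(CC=C(C)C)CC=C(C)C
F7 | step 7 | 4,4-bis(3-methylbut-2-en-1-yl)-3-[2-(trimethylsilyl)ethoxy]cyclobut-2-en-1-one | C[Si](C)(C)CCOC1=CC(=O)C1(CC=C(C)C)CC=C(C)C
F8 | step 7 | 2-iodo-4,4-bis(3-methylbut-2-en-1-yl)-3-[2-(trimethylsilyl)ethoxy]cyclobut-2-en-1-one | C[Si](C)(C)CCOC1=C(I)C(=O)C1(CC=C(C)C)CC=C(C)C
F9 | step 7 | methyl (2E)-3-{3,3-bis(3-methylbut-2-en-1-yl)-4-oxo-2-[2-(trimethylsilyl)ethoxy]cyclobut-1-en-1-yl}prop-2-enoate | C[Si](C)(C)CCOC1=C(/C=C/C(=O)OC)C(=O)C1(CC=C(C)C)CC=C(C)C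
F0 | step 11 | none | none
F10 | step 5 | dimethyl 3-phenylpentanedioate | COC(=O)CC(CC(=O)OC)c1ccccc1
A1 | alternative 1 | (3S)-3-(3,5-dimethoxyphenyl)-3-phenylpropanoic acid | OC(=O)C[C@H](c1cc(OC)cc(OC)c1)c1ccccc1
A2 | alternative 1 | (4S)-5,7-dimethoxy-4-phenylchroman-2-one | COc1cc(OC)c2c(c1)OC(=O)C[C@H]2c1ccccc1
A3 | alternative 2 | methyl (3S,8R)-8-methyl-5,7-dioxo-3-phenyldecanoate | CC[C@@H](C)C(=O)CC(=O)C[C@H](c1ccccc1)CC(=O)OC
A4 | alternative 2 | bis(trimethylsilyl) dienol ether of A3 (double-bond isomers; both stereocentres as in A3) | CC[C@@H](C)C(O[Si](C)(C)C)=CC(O[Si](C)(C)C)=C[C@H](c1ccccc1)CC(=O)OC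
A5 | alternative 2 | 2,2-bis(3-methylbut-2-enyl)propanedioyl dichloride | CC(C)=CCC(CC=C(C)C)(C(Cl)=O)C(Cl)=O
A6 | alternative 2 | methyl (3S)-3-{2,6-dihydroxy-5-[(2R)-2-methylbutanoyl]-3,3-bis(3-methylbut-2-enyl)-4-oxocyclohexa-1,5-dienyl}-3-phenylpropanoate | CC[C@@H](C)C(=O)C1=C(O)C([C@H](c2ccccc2)CC(=O)OC)=C(O)C(CC=C(C)C)(CC=C(C)C)C1=O
A7 | alternative 3 | methyl (3S)-9-methyl-6-(3-methylbut-2-enyl)-5-oxo-3-phenyldec-8-enoate | CC(C)=CCC(CC=C(C)C)C(=O)C[C@H](c1ccccc1)CC(=O)OC
A8 | alternative 3 | trimethylsilyl enol ether of A7 (double bond towards the diprenyl carbon) | CC(C)=CCC(CC=C(C)C)=C(O[Si](C)(C)C)C[C@H](c1ccccc1)CC(=O)OC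
A9 | alternative 3 | malonyl dichloride | O=C(Cl)CC(Cl)=O
A10 | alternative 3 | methyl (3S)-3-[2-hydroxy-3,3-bis(3-methylbut-2-enyl)-4,6-dioxocyclohex-1-enyl]-3-phenylpropanoate | OC1=C([C@H](c2ccccc2)CC(=O)OC)C(=O)CC(=O)C1(CC=C(C)C)CC=C(C)C
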